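The pitfall is to read an order in free catalyst from runs that never changed that charge. Ochre and teal differ in capture agent, 0.22 mM against 0.33 mM.

the same everywhere: substrate 22 mM; free catalyst 3.3 mM
- ochre: reagent 22 mM; capture agent 0.22 mM; run made earlier
- teal: reagent 22 mM; capture agent 0.33 mM; run made earlier
- flask: reagent 22.0 mM; capture agent 0.440 mM

- ochre (time / min: target / %): 10.0: 15.7; 25.0: 38.8; 50.0: 66.0; 80.0: 83.8; 120: 93.0
- teal (time / min: target / %): 8.00: 12.6; 15.0: 24.5; 30.0: 44.8; 60.0: 71.4; 120: 92.4

(scatter of a reading: 0.5 percentage points)

- apparent order in free catalyst when 30% of the substrate are converted (percent change of the rate of making target for one percent more free catalyst charged)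
- factor on the rate of making target when 30% of the substrate are converted if free catalyst is charged twice over

Our guess is that each capture agent removes one catalyst for good, and that the rate follows the working catalyst, the charge of free catalyst minus the charge of capture agent: 2.86 mM in the flask. Doubling the catalyst then multiplies the rate by 2.15, and the order is 1.15.

The runs test this weakly. Working catalyst predicts an ochre-to-teal ratio of 1.04. The mean first-order constants at 120 min give a reading of 1.03, with a scatter of 0.5 percentage points on each reading.

The forecast gives 1.3 and 2.4, higher than our 1.15 and 2.15, and says “This is largely a guess”.

The flask gives an order of 1.2, within the margin of the forecast, and a factor of 2.07, lower than forecast.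

    substrate + free catalyst → catalyst intermediate A (k = 64.0 /M/min)
    reagent + catalyst intermediate A ⇌ catalyst intermediate B (K = 31.0 /M, k = 64.0 /M/min)
    catalyst intermediate B ⇌ catalyst intermediate C (K = 0.990, k = 1.80 /min)
    catalyst intermediate C → free catalyst + target (k = 0.800 /min)
    catalyst intermediate A + capture agent → trapped intermediate (k = 240 /M/min)

In the flask, trapped intermediate stands at 12.7% of the catalyst after 0.150 h and still at 13.3% after 15.0 h, and the share our working catalyst set aside is 13.3%. In the flask, catalyst intermediate C goes on at 48 /h, slower than the forward 110 /h of catalyst intermediate B, while the 84 /h of catalyst intermediate A holds with reagent as charged, and reagent is down to 13.7% of its charge after 1.50 h. At 0.721 h catalyst intermediate A, the resting state of the round in the flask at that time, holds 52.7% of the catalyst.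

(The readings were generated by integration from invented constants; the scatter is artificial.)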